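**Retrosynthetic overview**

- Target 20 is a 5,7-dihydroxyflavone (rings A, C, B) with an (R)-1-methylpiperidin-2-yl ring on C6 of ring A. The strategy rests on that piperidine ring (primed atoms): N1'–C2' maps onto the C=N bond of an aryl aldimine and C3'–C6' onto a four-carbon diene, so C2', the only stereocentre, is made as the ring is made.
- Late disconnections: the C5/C7 methyl ethers; pyranone ring C at O1–C2 and C3–C(=O)Ph, back to an ortho-hydroxyacetophenone and benzoyl chloride; the acetyl group, back to the acetate of a symmetric 3,5-dimethoxyphenol, so the annulation can give only one regioisomer.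
- Piperidine adjustments (N–Me, N–Ts, removal of C4'=O) lead back to dihydropyridinone 7, which is cut into N-tosyl aldimine 4 and siloxydiene 5 (enantioselective Mannich–Michael, formal [4+2]).
- Ring order: ring A is bought in aldehyde 1, the piperidine ring closes in step 3, ring C closes in step 12, and ring B arrives with benzoyl chloride.

Key step: step 3

Assumption: one enantiomer of the planar-chiral ferrocenyl phosphine–thioether ligand is taken to direct the diene to the Re face of the aldimine carbon (R at C2'), by analogy with simpler aryl aldimines. A calibration run settles which one is used.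

**Step 1**
Reactants: 1 4-hydroxy-2,6-dimethoxybenzaldehyde
Product: 2 2,6-dimethoxy-4-(triisopropylsilyloxy)benzaldehyde
Conditions: i-Pr3SiCl (1.2 equiv), imidazole (2.5 equiv), DMF, 0 °C → rt
Reagents that add atoms: triisopropylsilyl chloride, CC(C)[Si](Cl)(C(C)C)C(C)C
Why: Imidazole-promoted O-silylation (silyl ether formation) of the acidic para-hydroxyl masks the one oxygen that later becomes O1 of the pyranone and keeps it distinct from the two methyl ethers.

**Step 2**
Reactants: 2 2,6-dimethoxy-4-(triisopropylsilyloxy)benzaldehyde; 3 4-methylbenzenesulfonamide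
Product: 4 (E)-N-{[2,6-dimethoxy-4-(triisopropylsilyloxy)phenyl]methylidene}-4-methylbenzenesulfonamide
Conditions: Ti(OEt)4 (2 equiv), toluene, 80 °C
Reagents that add atoms: none
Why: Titanium tetraethoxide serves as Lewis acid and water scavenger in the dehydrative condensation of the sulfonamide with the hindered, donor-rich aldehyde (N-sulfonyl imine formation); the aldimine should form as the E isomer and the neutral medium spares the aryl silyl ether.

**Step 3**
Reactants: 4 (E)-N-{[2,6-dimethoxy-4-(triisopropylsilyloxy)phenyl]methylidene}-4-methylbenzenesulfonamide; 5 (E)-1-methoxy-3-(trimethylsilyloxy)buta-1,3-diene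
Product: 7 (R)-2-[2,6-dimethoxy-4-(triisopropylsilyloxy)phenyl]-1-tosyl-2,3-dihydropyridin-4(1H)-one, via Mannich adduct 6 (not isolated)
Conditions: CuBr (5 mol %), 1-(tert-butylsulfanyl)-2-(diphenylphosphino)ferrocene (5.5 mol %, as whichever enantiomer delivers R at C2'), AgClO4 (5 mol %), 5 (2 equiv), CH2Cl2, −20 °C → rt; then CF3CO2H (5 mol %), 0 °C, 15 min; aq NaHCO3
Reagents that add atoms: none
Why: The cationic monovalent copper centre, held by the imine nitrogen and one sulfonyl oxygen of 4, activates the C=N bond, and the terminal CH2 of diene 5 adds to the aldimine carbon in a Mukaiyama–Mannich step that forms C2'–C3' and gives the open-chain β-methoxy enone 6. On brief acid treatment the sulfonamide nitrogen adds to C6' of that enone, closing the piperidine ring at N1'–C6' by a 6-endo-trig aza-Michael addition, and methanol is then eliminated to leave enaminone 7. The closest known reaction is the copper-catalysed enantioselective formal aza-Diels–Alder reaction of N-sulfonyl aryl aldimines with siloxydienes. The single new stereocentre C2' is set in the Mannich step by the planar-chiral phosphine–thioether ligand, which in the two-point-bound imine complex should block the Si face so that the diene adds to the Re face and gives R. The step needs enantioface selectivity and enough electrophilicity in a donor-rich, doubly ortho-substituted aldimine; the N-tosyl group supplies both the activation and the second donor atom for a rigid chelate, and the E geometry of 4 makes the bound imine a single species. Acid contact is kept short and cold because the benzylic C2'–N bond on a ring with three oxygen donors can ionise.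

**Step 4**
Reactants: 7 (R)-2-[2,6-dimethoxy-4-(triisopropylsilyloxy)phenyl]-1-tosyl-2,3-dihydropyridin-4(1H)-one
Product: 8 (R)-2-[2,6-dimethoxy-4-(triisopropylsilyloxy)phenyl]-1-tosylpiperidin-4-one
Conditions: LiBH(s-Bu)3 (L-Selectride, 1.1 equiv), THF, −78 °C; then aq NH4Cl
Reagents that add atoms: none
Why: The bulky trialkylborohydride delivers hydride to C6' of the vinylogous sulfonimide (conjugate 1,4-reduction) and the enolate is protonated cold, so C5'=C6' is saturated without touching C2' or the silyl ether.

**Step 5**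
Reactants: 8 (R)-2-[2,6-dimethoxy-4-(triisopropylsilyloxy)phenyl]-1-tosylpiperidin-4-one
Product: 9 N'-{(2R)-2-[2,6-dimethoxy-4-(triisopropylsilyloxy)phenyl]-1-tosylpiperidin-4-ylidene}-4-methylbenzenesulfonohydrazide (C=N isomer mixture)
Conditions: TsNHNH2 (1.1 equiv), EtOH, 50 °C
Reagents that add atoms: 4-methylbenzenesulfonohydrazide, Cc1ccc(cc1)S(=O)(=O)NN
Why: Condensation of the unhindered C4' ketone with the sulfonyl hydrazide (tosylhydrazone formation) runs in neutral ethanol, avoiding acid that could ionise the benzylic C2'–N bond.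

**Step 6**
Reactants: 9 N'-{(2R)-2-[2,6-dimethoxy-4-(triisopropylsilyloxy)phenyl]-1-tosylpiperidin-4-ylidene}-4-methylbenzenesulfonohydrazide
Product: 10 (R)-2-[2,6-dimethoxy-4-(triisopropylsilyloxy)phenyl]-1-tosylpiperidine
Conditions: catecholborane (2.5 equiv), CHCl3, 0 °C → rt; then NaOAc·3H2O, reflux
Reagents that add atoms: none
Why: Catecholborane hydroborates the C=N bond and acetate then triggers loss of sulfinate and dinitrogen from the hydrazine (Caglioti-type tosylhydrazone reduction), replacing the C4' carbonyl by CH2 under conditions that spare the N-tosyl group, the silyl ether and C2'.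

**Step 7**
Reactants: 10 (R)-2-[2,6-dimethoxy-4-(triisopropylsilyloxy)phenyl]-1-tosylpiperidine
Product: 11 (R)-2-[2,6-dimethoxy-4-(triisopropylsilyloxy)phenyl]piperidine
Conditions: sodium naphthalenide (NaC10H8, ca. 4 equiv), THF, −78 °C; then H2O
Reagents that add atoms: none
Why: Single-electron transfer from the arene radical anion to the tosyl group cleaves the N–S bond (reductive desulfonylation) at −78 °C, where the trioxygenated ring, the methyl ethers and the silyl ether are not reduced.

**Step 8**
Reactants: 11 (R)-2-[2,6-dimethoxy-4-(triisopropylsilyloxy)phenyl]piperidine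
Product: 12 (R)-2-[2,6-dimethoxy-4-(triisopropylsilyloxy)phenyl]-1-methylpiperidine
Conditions: aq CH2O (37 %, 3 equiv), NaBH(OAc)3 (2 equiv), ClCH2CH2Cl, rt
Reagents that add atoms: formaldehyde, C=O
Why: Reductive amination: the secondary amine condenses with formaldehyde to an iminium ion that the mild acetoxyborohydride reduces at once, giving the N-methyl group without quaternisation, while the still-silylated ring does not compete for formaldehyde.

**Step 9**
Reactants: 12 (R)-2-[2,6-dimethoxy-4-(triisopropylsilyloxy)phenyl]-1-methylpiperidine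
Product: 14 3,5-dimethoxy-4-[(2R)-1-methylpiperidin-2-yl]phenyl acetate, via phenol 13 (not isolated)
Conditions: n-Bu4NF (1.1 equiv), THF, 0 °C; then Ac2O (1.5 equiv), Et3N, 0 °C → rt
Reagents that add atoms: acetic anhydride, CC(=O)OC(C)=O
Why: Fluoride cleaves the aryl O–Si bond and the phenoxide is acetylated in the same flask (desilylation then O-acylation), so the free para-aminoalkyl phenol is never handled.

**Step 10**
Reactants: 14 3,5-dimethoxy-4-[(2R)-1-methylpiperidin-2-yl]phenyl acetate
Product: 15 1-{6-hydroxy-2,4-dimethoxy-3-[(2R)-1-methylpiperidin-2-yl]phenyl}ethan-1-one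
Conditions: BF3·OEt2 (4 equiv), ClCH2CH2Cl, 80 °C; then aq NaOAc/MeOH, 50 °C; aq NaHCO3
Reagents that add atoms: none
Why: Fries rearrangement: the Lewis acid activates the aryl ester and the acyl group migrates to one of the two equivalent carbons ortho to the oxygen (the para position carries the piperidine), giving a boron-chelated ortho-hydroxy ketone whose carbonyl is tied to the phenol oxygen, so the neighbouring methyl ether should not be cleaved.

**Step 11**
Reactants: 15 1-{6-hydroxy-2,4-dimethoxy-3-[(2R)-1-methylpiperidin-2-yl]phenyl}ethan-1-one; 16 benzoyl chloride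
Product: 17 2-acetyl-3,5-dimethoxy-4-[(2R)-1-methylpiperidin-2-yl]phenyl benzoate
Conditions: pyridine, 0 °C → rt
Reagents that add atoms: none
Why: O-Acylation of the hydrogen-bonded phenol with the acid chloride in pyridine gives the aryl benzoate needed for the Baker–Venkataraman sequence.

**Step 12**
Reactants: 17 2-acetyl-3,5-dimethoxy-4-[(2R)-1-methylpiperidin-2-yl]phenyl benzoate
Product: 19 5,7-dimethoxy-6-[(2R)-1-methylpiperidin-2-yl]-2-phenyl-4H-chromen-4-one, via diketone 18 (not isolated)
Conditions: KOt-Bu (3 equiv), THF, 0 °C → rt; then AcOH, conc. HCl, 50 °C; aq NaHCO3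
Reagents that add atoms: none
Why: Baker–Venkataraman rearrangement: the ketone enolate attacks the neighbouring ester carbonyl so that the benzoyl group moves from O to C, and in acid the 1,3-diketone closes by attack of the single free phenol on the benzoyl carbonyl with loss of water (cyclodehydration), so only one flavone regioisomer can form.

**Step 13**
Reactants: 19 5,7-dimethoxy-6-[(2R)-1-methylpiperidin-2-yl]-2-phenyl-4H-chromen-4-one
Product: 20 5,7-dihydroxy-6-[(2R)-1-methylpiperidin-2-yl]-2-phenyl-4H-chromen-4-one
Conditions: BBr3 (6 equiv), CH2Cl2, −78 °C → rt; MeOH, then aq NaHCO3 to pH 7–8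
Reagents that add atoms: none
Why: Boron tribromide cleaves both aryl methyl ethers (Lewis-acid-mediated ether cleavage), the C5 ether helped by chelation to the C4 carbonyl and the C7 ether twisted out of plane by the C6 substituent; the excess allows for complexation by the amine and the low temperature protects C2'.

**Compound list**

1 | 4-hydroxy-2,6-dimethoxybenzaldehyde | COc1cc(O)cc(OC)c1C=O | starting material
2 | 2,6-dimethoxy-4-(triisopropylsilyloxy)benzaldehyde | COc1cc(O[Si](C(C)C)(C(C)C)C(C)C)cc(OC)c1C=O | intermediate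
3 | 4-methylbenzenesulfonamide | Cc1ccc(cc1)S(N)(=O)=O | starting material
4 | (E)-N-{[2,6-dimethoxy-4-(triisopropylsilyloxy)phenyl]methylidene}-4-methylbenzenesulfonamide | Cc1ccc(cc1)S(=O)(=O)/N=C/c1c(OC)cc(O[Si](C(C)C)(C(C)C)C(C)C)cc1OC | intermediate
5 | (E)-1-methoxy-3-(trimethylsilyloxy)buta-1,3-diene | CO/C=C/C(=C)O[Si](C)(C)C | starting material
6 | N-{(1R,4E)-1-[2,6-dimethoxy-4-(triisopropylsilyloxy)phenyl]-5-methoxy-3-oxopent-4-en-1-yl}-4-methylbenzenesulfonamide (Mannich adduct) | Cc1ccc(cc1)S(=O)(=O)N[C@H](CC(=O)/C=C/OC)c1c(OC)cc(O[Si](C(C)C)(C(C)C)C(C)C)cc1OC | intermediate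
7 | (R)-2-[2,6-dimethoxy-4-(triisopropylsilyloxy)phenyl]-1-tosyl-2,3-dihydropyridin-4(1H)-one | Cc1ccc(cc1)S(=O)(=O)N1C=CC(=O)C[C@@H]1c1c(OC)cc(O[Si](C(C)C)(C(C)C)C(C)C)cc1OC | intermediate
8 | (R)-2-[2,6-dimethoxy-4-(triisopropylsilyloxy)phenyl]-1-tosylpiperidin-4-one | Cc1ccc(cc1)S(=O)(=O)N1CCC(=O)C[C@@H]1c1c(OC)cc(O[Si](C(C)C)(C(C)C)C(C)C)cc1OC | intermediate
9 | N'-{(2R)-2-[2,6-dimethoxy-4-(triisopropylsilyloxy)phenyl]-1-tosylpiperidin-4-ylidene}-4-methylbenzenesulfonohydrazide | Cc1ccc(cc1)S(=O)(=O)N1CCC(=NNS(=O)(=O)c2ccc(C)cc2)C[C@@H]1c1c(OC)cc(O[Si](C(C)C)(C(C)C)C(C)C)cc1OC | intermediate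
10 | (R)-2-[2,6-dimethoxy-4-(triisopropylsilyloxy)phenyl]-1-tosylpiperidine | Cc1ccc(cc1)S(=O)(=O)N1CCCC[C@@H]1c1c(OC)cc(O[Si](C(C)C)(C(C)C)C(C)C)cc1OC | intermediate
11 | (R)-2-[2,6-dimethoxy-4-(triisopropylsilyloxy)phenyl]piperidine | N1CCCC[C@@H]1c1c(OC)cc(O[Si](C(C)C)(C(C)C)C(C)C)cc1OC | intermediate
12 | (R)-2-[2,6-dimethoxy-4-(triisopropylsilyloxy)phenyl]-1-methylpiperidine | CN1CCCC[C@@H]1c1c(OC)cc(O[Si](C(C)C)(C(C)C)C(C)C)cc1OC | intermediate
13 | 3,5-dimethoxy-4-[(2R)-1-methylpiperidin-2-yl]phenol | CN1CCCC[C@@H]1c1c(OC)cc(O)cc1OC | intermediate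
14 | 3,5-dimethoxy-4-[(2R)-1-methylpiperidin-2-yl]phenyl acetate | CN1CCCC[C@@H]1c1c(OC)cc(OC(C)=O)cc1OC | intermediate
15 | 1-{6-hydroxy-2,4-dimethoxy-3-[(2R)-1-methylpiperidin-2-yl]phenyl}ethan-1-one | CN1CCCC[C@@H]1c1c(OC)cc(O)c(C(C)=O)c1OC | intermediate
16 | benzoyl chloride | O=C(Cl)c1ccccc1 | starting material
17 | 2-acetyl-3,5-dimethoxy-4-[(2R)-1-methylpiperidin-2-yl]phenyl benzoate | CN1CCCC[C@@H]1c1c(OC)cc(OC(=O)c2ccccc2)c(C(C)=O)c1OC | intermediate
18 | 1-{6-hydroxy-2,4-dimethoxy-3-[(2R)-1-methylpiperidin-2-yl]phenyl}-3-phenylpropane-1,3-dione | CN1CCCC[C@@H]1c1c(OC)cc(O)c(C(=O)CC(=O)c2ccccc2)c1OC | intermediate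
19 | 5,7-dimethoxy-6-[(2R)-1-methylpiperidin-2-yl]-2-phenyl-4H-chromen-4-one | CN1CCCC[C@@H]1c1c(OC)cc2oc(-c3ccccc3)cc(=O)c2c1OC | intermediate
20 | 5,7-dihydroxy-6-[(2R)-1-methylpiperidin-2-yl]-2-phenyl-4H-chromen-4-one | CN1CCCC[C@@H]1c1c(O)cc2oc(-c3ccccc3)cc(=O)c2c1O | target

**Step count and risks**

Total steps: 13. Longest linear sequence: 13 steps (1 → 20).

Steps most likely to fail:

Step 3. The donor-rich, doubly ortho-substituted aldimine may be too weakly electrophilic, so that Mannich addition is slow and diene and imine hydrolyse instead. Enantioface discrimination may be poor for this 2,6-disubstituted aryl group. Acid-induced ionisation of the benzylic C2'–N bond during ring closure may erode optical purity. The fallback sets out from aldehyde 2 and rejoins the route at amine 11, using an auxiliary-controlled addition in place of the catalytic cycloaddition. Condensation of 2 with (S)-tert-butanesulfinamide (Ti(OEt)4, THF) should give (S,E)-N-{[2,6-dimethoxy-4-(triisopropylsilyloxy)phenyl]methylidene}-2-methylpropane-2-sulfinamide F1. The Grignard reagent made from 1-bromo-4-chlorobutane and magnesium, 4-chlorobutylmagnesium bromide F2, is added in CH2Cl2 at −48 °C; addition through the chelated chair transition state should give (S)-N-{(1R)-5-chloro-1-[2,6-dimethoxy-4-(triisopropylsilyloxy)phenyl]pentyl}-2-methylpropane-2-sulfinamide F3. Deprotonation with KN(SiMe3)2 in THF closes the ring by 6-exo-tet N-alkylation to (R)-2-[2,6-dimethoxy-4-(triisopropylsilyloxy)phenyl]-1-[(S)-tert-butylsulfinyl]piperidine F4. Brief treatment with HCl in MeOH at 0 °C removes the sulfinyl group and should give 11; the sense of addition would be confirmed, since the ortho-methoxy groups could perturb the chelate.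

Step 10. The tertiary amine may sequester the Lewis acid so that acyl migration stalls. At the temperature then needed, a methyl ether may be cleaved or the benzylic C–N bond may ionise with loss of configurational purity. The fallback sets out from silyl ether 12 and rejoins the route at flavone 19, building ring C by palladium-catalysed carbonylation instead of acyl migration and rearrangement. Desilylation of 12 with n-Bu4NF alone gives phenol 13, this time isolated. Mono-iodination ortho to the hydroxyl (I2, NaHCO3, aq THF, 0 °C) should give 2-iodo-3,5-dimethoxy-4-[(2R)-1-methylpiperidin-2-yl]phenol F5. Carbonylative Sonogashira coupling with phenylacetylene under CO (PdCl2(PPh3)2, Et2NH, DMF, 60 °C), followed in the same flask by 6-endo addition of the phenol to the ynone, should give 19, bypassing steps 10 to 12.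

Step 13. Cleavage of the non-chelated C7 methyl ether may be incomplete, and the prolonged Lewis-acid exposure needed to force it may erode configuration at C2'. The fallback sets out from 19 and ends at target 20, splitting the deprotection into two mechanistically different stages. BCl3 (CH2Cl2, −78 → 0 °C) removes only the chelated C5 methyl group and should give 5-hydroxy-7-methoxy-6-[(2R)-1-methylpiperidin-2-yl]-2-phenyl-4H-chromen-4-one F6. The remaining ether, para to the carbonyl, is then cleaved by SN2 attack of a thiolate at the methyl carbon (NaSEt, DMF, 100 °C) with no Lewis acid present, giving 20 after neutralisation.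

**Further compounds**

F1 | step 3 | (S,E)-N-{[2,6-dimethoxy-4-(triisopropylsilyloxy)phenyl]methylidene}-2-methylpropane-2-sulfinamide | CC(C)(C)[S@](=O)/N=C/c1c(OC)cc(O[Si](C(C)C)(C(C)C)C(C)C)cc1OC
F2 | step 3 | 4-chlorobutylmagnesium bromide | ClCCCC[Mg]Br
F3 | step 3 | (S)-N-{(1R)-5-chloro-1-[2,6-dimethoxy-4-(triisopropylsilyloxy)phenyl]pentyl}-2-methylpropane-2-sulfinamide | CC(C)(C)[S@](=O)N[C@H](CCCCCl)c1c(OC)cc(O[Si](C(C)C)(C(C)C)C(C)C)cc1OC
F4 | step 3 | (R)-2-[2,6-dimethoxy-4-(triisopropylsilyloxy)phenyl]-1-[(S)-tert-butylsulfinyl]piperidine | CC(C)(C)[S@](=O)N1CCCC[C@@H]1c1c(OC)cc(O[Si](C(C)C)(C(C)C)C(C)C)cc1OC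
F5 | step 10 | 2-iodo-3,5-dimethoxy-4-[(2R)-1-methylpiperidin-2-yl]phenol | CN1CCCC[C@@H]1c1c(OC)cc(O)c(I)c1OC
F6 | step 13 | 5-hydroxy-7-methoxy-6-[(2R)-1-methylpiperidin-2-yl]-2-phenyl-4H-chromen-4-one | CN1CCCC[C@@H]1c1c(OC)cc2oc(-c3ccccc3)cc(=O)c2c1O
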